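The runs stem from a simulated flask on assumed constants; scatter was added.

The constants are hidden, but the readings fold them with the charges and the time into one dimensionless number.

- autumn: electrophile 0.10 M; nucleophile 0.30 M; buffer base 0.10 M; buffer acid 0.030 M; the very flask that is asked about, followed so far
- flask: electrophile 0.10 M; nucleophile 0.300 M; buffer base 0.100 M; buffer acid 0.0300 M; time 4.0 h

autumn run (percent of the electrophile charged)

| time / min | electrophile / % | target / % |
|---|---|---|
| 4.00 | 93.3 | 5.6 |
| 6.00 | 90.8 | 6.2 |
| 10.0 | 84.7 | 10.8 |
| 20.0 | 72.8 | 19.6 |
| 30.0 | 63.0 | 26.0 |
| 50.0 | 48.8 | 37.7 |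

(scatter of a reading: 0.5 percentage points)

- what was read earlier has a scatter of 0.5 percentage points, one standard deviation
- the earlier runs do not show the pH; that part of a forecast is a guess

- part of the electrophile that has reacted at 4.0 h
- pH of the solution at 4.0 h

The nucleophile is charged at M = 3.00 times the electrophile, and the smaller charge makes the electrophile the limiting reagent, so the end state to expect has little electrophile left. How little depends on the reach, the logarithm of (M − r)/(M·u), with r the fraction reacted and u the fraction left. Under a one-to-one second-order law, at a fixed charge of electrophile, the reach grows in proportion to time and to M less one.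

The autumn reading at 50.0 min gives 0.530, so under that law the reach at 4.0 h is 2.55. That leaves 5.37 %, so this reckoning has 94.6 % reacted.

One number is not quite enough. At 20.0 min it puts 73.8 % left, while the reading is 72.8 %, a gap of 1 percentage point against a scatter of 0.5 points. The reach also counts loss, not target: the autumn readings at 50.0 min put target at 73.6 % of the reacted electrophile. The reach says nothing of the pH.

The forecast stands lower than this reckoning, at 92 % and pH 6, allowing for “possible slowing as the buffer is used up”.

The flask gives 91.3 % reacted and pH 6.71, both within the margins of the forecast.

    2 electrophile → homo dimer (k = 1.60 M⁻¹ h⁻¹)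
    protonated nucleophile ⇌ nucleophile + acid, settled at all times (K = 7.90 × 10⁻⁷ M)
    electrophile + nucleophile ⇌ acid + target + leaving group (K = 4.50 × 10⁻⁶ M, k = 2.50 M⁻¹ h⁻¹)
    buffer acid ⇌ buffer base + acid, settled at all times (K = 2.50 × 10⁻⁷ M)

That result is a reach of 2.08 in the flask, with 71.8 % of the electrophile charged standing as target. In the neighbouring flask with 1.2 M of nucleophile, M is 12.0, and scaling by M less one takes the reach to 14.0, which leaves <0.001 %. That neighbouring flask gives 99.9 % reacted, with 0.15 % of the electrophile left, more than reckoned, and 94.5 % target.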